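**Plan**
- Retrosynthesis: the 7-OH is masked as a benzyl ether. The oxygen ring (ring C) is then cut at O1–C8a and C4–C4a in a single operation, giving a ring-A aryl iodide and an (S)-3-bromo-2-arylpropan-1-ol that carries C2, C3, C4 and ring B.
- The bromo alcohol is cut at C–Br to a prochiral 3-aryloxetane, and this at the ring B–C3 bond to an arylboronic acid and 3-iodooxetane.
- Enabling feature: C4a and C8a of ring A are neighbours and carry C4 and O1 of one three-carbon chain, and C8 bears a methoxy group. An iodide at C8a therefore has exactly one free ortho C–H (C4a) and one blocked ortho position (C8), as a palladium/norbornene ortho-alkylation with ipso-etherification requires.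
- Forward: ring B is joined to the oxetane (steps 1–2), the oxetane is opened to the chain (step 3), the ring-A iodide is prepared (steps 4–6), ring C is closed onto ring A (step 7), and the benzyl group is removed (step 8).
- Stereochemistry: the only stereocentre, C3 (S), is set by the catalyst-controlled desymmetrising oxetane opening in step 3 and is a spectator afterwards.

Key step: step 7

Assumption: the sense of induction in the squaramide-catalysed oxetane opening is taken to be purely catalyst-controlled, so the catalyst enantiomer that delivers the (S)-bromohydrin is the one used.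

**Step 1**
Reactants: 1 1,2,3,4-tetramethoxybenzene
Product: 4 (2,3,4,5-tetramethoxyphenyl)boronic acid, via aryllithium 2 (not isolated), via lithium triisopropoxyborate 3 (not isolated)
Conditions: n-BuLi, TMEDA, THF, 0 °C; B(Oi-Pr)3, −78 °C to rt; aq. HCl
Reagents that add atoms: n-butyllithium [Li]CCCC (lithium of 2 and 3); triisopropyl borate CC(C)OB(OC(C)C)OC(C)C (boron, and the isopropoxy groups of 3); water O (hydroxyl oxygens of 4)
Why: Both ring hydrogens of 1 are equivalent and ortho to a methoxy group, so directed ortho-lithiation followed by borate trapping and acidic hydrolysis should deliver a single boronic acid.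

**Step 2**
Reactants: 4 (2,3,4,5-tetramethoxyphenyl)boronic acid; 5 3-iodooxetane
Product: 6 3-(2,3,4,5-tetramethoxyphenyl)oxetane
Conditions: NiI2 (cat.), trans-2-aminocyclohexanol·HCl (cat.), NaN(SiMe3)2, i-PrOH, 80 °C
Reagents that add atoms: none
Why: Nickel-catalysed Suzuki–Miyaura coupling of arylboronic acids with secondary alkyl iodides under amino-alcohol ligation is an established entry to 3-aryloxetanes, the oxetan-3-yl radical being captured by aryl nickel without ring opening, and it forms the ring B–C3 bond.

**Step 3**
Reactants: 6 3-(2,3,4,5-tetramethoxyphenyl)oxetane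
Product: 8 (S)-3-bromo-2-(2,3,4,5-tetramethoxyphenyl)propan-1-ol, via trimethylsilyl ether 7 (not isolated)
Conditions: Me3SiBr, chiral arylpyrrolidine-derived squaramide hydrogen-bond donor (5 mol %), t-BuOMe, −78 °C; then MeOH, 0 °C
Reagents that add atoms: bromotrimethylsilane C[Si](C)(C)Br (bromine of 8; the silyl group of 7)
Why: Catalytic enantioselective desymmetrising ring opening of a prochiral 3-substituted oxetane: the chiral squaramide binds bromide and directs its SN2 attack to one of the two enantiotopic O–CH2 carbons of the silylated oxetane, which sets the stereocentre (the later C3) as S, and base-free methanolysis then releases the alcohol without risk of oxetane re-closure.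

**Step 4**
Reactants: 9 1,3-dibromo-2-methoxybenzene (2,6-dibromoanisole)
Product: 12 3-bromo-2-methoxyphenol, via aryllithium 10 (not isolated), via lithium trimethoxyborate 11 (not isolated)
Conditions: n-BuLi (1.0 equiv), THF, −78 °C; B(OMe)3, −78 °C to rt; AcOH, 30% aq. H2O2, 0 °C to rt
Reagents that add atoms: n-butyllithium [Li]CCCC (lithium of 10 and 11); trimethyl borate COB(OC)OC (boron and methoxy groups of 11); hydrogen peroxide OO (phenol oxygen of 12)
Why: Bromine–lithium exchange at one of the two equivalent C–Br bonds is fast at −78 °C, the aryllithium sits meta to the remaining bromine and so cannot collapse to an aryne, and borate formation followed by peroxide oxidation (1,2-aryl shift from boron to oxygen) is a standard aryl halide to phenol conversion.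

**Step 5**
Reactants: 12 3-bromo-2-methoxyphenol
Product: 13 1-(benzyloxy)-3-bromo-2-methoxybenzene
Conditions: BnBr, K2CO3, DMF, rt
Reagents that add atoms: benzyl bromide BrCc1ccccc1
Why: Williamson ether synthesis of a phenoxide with a benzylic bromide, which installs a 7-O protecting group that tolerates base and palladium and leaves by hydrogenolysis.

**Step 6**
Reactants: 13 1-(benzyloxy)-3-bromo-2-methoxybenzene
Product: 14 1-(benzyloxy)-3-iodo-2-methoxybenzene
Conditions: CuI (5 mol %), trans-N,N′-dimethylcyclohexane-1,2-diamine (10 mol %), NaI, 1,4-dioxane, 110 °C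
Reagents that add atoms: sodium iodide [Na+].[I-]
Why: Copper-catalysed aromatic Finkelstein exchange, driven by the low solubility of NaBr in dioxane, converts the bromide into the iodide that the palladium/norbornene step needs for fast oxidative addition.

**Step 7**
Reactants: 14 1-(benzyloxy)-3-iodo-2-methoxybenzene; 8 (S)-3-bromo-2-(2,3,4,5-tetramethoxyphenyl)propan-1-ol
Product: 15 (3S)-7-(benzyloxy)-8-methoxy-3-(2,3,4,5-tetramethoxyphenyl)-3,4-dihydro-2H-chromene
Conditions: Pd(OAc)2 (10 mol %), XPhos (20 mol %), norbornene, Cs2CO3, 1,4-dioxane, 90 °C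
Reagents that add atoms: none
Why: Proposed new method: zerovalent palladium should insert into the C8a–I bond of 14, norbornene then inserts and relays the metal to C4a–H to give an aryl–norbornyl palladacycle of divalent palladium, which takes up the primary C–Br bond of 8 by SN2-type oxidative addition to tetravalent palladium and forms C4–C4a on reductive elimination. Because C8 (OMe) and C4a (new alkyl) now flank the metal, norbornene is expelled by β-carbon elimination, the caesium alkoxide of the tether binds the divalent aryl palladium, and C–O reductive elimination from the seven-membered oxapalladacycle forms O1–C8a, closing the six-membered oxygen ring (ring C) in an overall [3+3] annulation. The closest known reaction types are Catellani ortho-alkylation with ipso C–O closure from epoxides (dihydrobenzofurans) or ipso C–N closure from bromoalkyl amines (tetrahydroquinolines), together with palladium-catalysed intramolecular etherification of aryl halides by primary alcohols; the combination with a free 3-bromopropanol has not been shown. No stereocentre is created: C3 comes from 8, is never bonded to palladium and carries no acidic hydrogen, so its S configuration should pass into 15 unchanged. Site selectivity is fixed by the substrate, since the 8-methoxy group blocks one ortho position and leaves C4a as the only C–H next to palladium, and the same group supplies the ortho substituent needed for clean norbornene extrusion after a single alkylation. The required chemoselectivity, C–O reductive elimination ahead of β-hydride elimination of the palladium alkoxide and ahead of base-induced oxetane closure or dehydrobromination of 8, is what the bulky electron-rich XPhos ligand, the intramolecular six-ring closure and the poorly soluble carbonate in dioxane are meant to secure.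

**Step 8**
Reactants: 15 (3S)-7-(benzyloxy)-8-methoxy-3-(2,3,4,5-tetramethoxyphenyl)-3,4-dihydro-2H-chromene
Product: 16 (3S)-8-methoxy-3-(2,3,4,5-tetramethoxyphenyl)-3,4-dihydro-2H-chromen-7-ol
Conditions: H2 (1 atm), Pd/C, EtOAc–MeOH, rt
Reagents that add atoms: none
Why: Hydrogenolysis of the benzyl aryl ether; neither ring-C C–O bond is benzylic, the aryl methyl ethers are inert and C3 bears no activating heteroatom, so the S configuration should be retained.

**Compound list**
1 | 1,2,3,4-tetramethoxybenzene | COc1ccc(OC)c(OC)c1OC | starting material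
2 | (2,3,4,5-tetramethoxyphenyl)lithium | [Li]c1cc(OC)c(OC)c(OC)c1OC | intermediate
3 | lithium triisopropoxy(2,3,4,5-tetramethoxyphenyl)borate | [Li+].COc1cc([B-](OC(C)C)(OC(C)C)OC(C)C)c(OC)c(OC)c1OC | intermediate
4 | (2,3,4,5-tetramethoxyphenyl)boronic acid | COc1cc(B(O)O)c(OC)c(OC)c1OC | intermediate
5 | 3-iodooxetane | IC1COC1 | starting material
6 | 3-(2,3,4,5-tetramethoxyphenyl)oxetane | COc1cc(C2COC2)c(OC)c(OC)c1OC | intermediate
7 | (S)-[3-bromo-2-(2,3,4,5-tetramethoxyphenyl)propoxy]trimethylsilane | COc1cc([C@H](CBr)CO[Si](C)(C)C)c(OC)c(OC)c1OC | intermediate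
8 | (S)-3-bromo-2-(2,3,4,5-tetramethoxyphenyl)propan-1-ol | COc1cc([C@H](CBr)CO)c(OC)c(OC)c1OC | intermediate
9 | 1,3-dibromo-2-methoxybenzene (2,6-dibromoanisole) | COc1c(Br)cccc1Br | starting material
10 | (3-bromo-2-methoxyphenyl)lithium | [Li]c1cccc(Br)c1OC | intermediate
11 | lithium (3-bromo-2-methoxyphenyl)trimethoxyborate | [Li+].COc1c(Br)cccc1[B-](OC)(OC)OC | intermediate
12 | 3-bromo-2-methoxyphenol | COc1c(O)cccc1Br | intermediate
13 | 1-(benzyloxy)-3-bromo-2-methoxybenzene | COc1c(Br)cccc1OCc1ccccc1 | intermediate
14 | 1-(benzyloxy)-3-iodo-2-methoxybenzene | COc1c(I)cccc1OCc1ccccc1 | intermediate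
15 | (3S)-7-(benzyloxy)-8-methoxy-3-(2,3,4,5-tetramethoxyphenyl)-3,4-dihydro-2H-chromene | COc1cc([C@H]2COc3c(ccc(OCc4ccccc4)c3OC)C2)c(OC)c(OC)c1OC | intermediate
16 | (3S)-8-methoxy-3-(2,3,4,5-tetramethoxyphenyl)-3,4-dihydro-2H-chromen-7-ol | COc1cc([C@H]2COc3c(ccc(O)c3OC)C2)c(OC)c(OC)c1OC | target

**Step count**
Total: 8 steps. Longest linear sequence: 5 steps (steps 1, 2, 3, 7, 8; the ring-A branch, steps 4, 5, 6, 7, 8, is equally long).

**Steps most likely to fail**

Step 7 (the annulation). Three processes could divert it:
- β-hydride elimination from the palladium alkoxide, which would end the sequence by ipso-hydrogenation instead of C–O bond formation.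
- Base-induced loss of HBr or re-closure to the oxetane, consuming 8 before it reaches the palladacycle.
- Slow oxidative addition of the β-branched bromide to the palladacycle.

The fallback sets out from 13 and 8 and returns at 15, forming the same two bonds in separate, known operations. Bromide 13 would be iodinated para to the benzyloxy group (N-iodosuccinimide, cat. CF3CO2H, MeCN, rt) to give 1-(benzyloxy)-3-bromo-4-iodo-2-methoxybenzene F1. Alcohol 8 would be silylated (t-BuMe2SiCl, imidazole, CH2Cl2) to (S)-[3-bromo-2-(2,3,4,5-tetramethoxyphenyl)propoxy](tert-butyl)dimethylsilane F2. Zinc insertion into its C–Br bond (Zn dust, cat. I2, DMA, 70 °C) would give, in solution, (S)-[3-[(tert-butyldimethylsilyl)oxy]-2-(2,3,4,5-tetramethoxyphenyl)propyl]zinc bromide F3. Negishi coupling of this reagent at the C–I bond of the dihalide (PdCl2(dppf), THF–DMA, 40 °C) would form C4–C4a and give (S)-[3-[4-(benzyloxy)-2-bromo-3-methoxyphenyl]-2-(2,3,4,5-tetramethoxyphenyl)propoxy](tert-butyl)dimethylsilane F4. Desilylation (Bu4NF, THF) would give (S)-3-[4-(benzyloxy)-2-bromo-3-methoxyphenyl]-2-(2,3,4,5-tetramethoxyphenyl)propan-1-ol F5. Palladium-catalysed intramolecular aryl etherification (Pd(OAc)2, 2-(di-tert-butylphosphino)-1,1′-binaphthyl, Cs2CO3, toluene, 80 °C) would then close O1–C8a and give 15.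

Step 3 (enantioselective oxetane opening). An uncatalysed opening, or one assisted by the very electron-rich aryl group, could compete with the catalyst-bound pathway. The ortho-methoxy group could also disturb substrate binding. Either would erode the enantiomeric purity of C3.

The fallback sets out from 6 and returns at 8, replacing asymmetric catalysis by enzymatic desymmetrisation. Oxetane 6 would be hydrolysed (0.5 M H2SO4, THF–H2O, 50 °C) to 2-(2,3,4,5-tetramethoxyphenyl)propane-1,3-diol F6. Lipase-catalysed mono-acetylation (a Pseudomonas cepacia or porcine pancreatic lipase selected for the required sense, vinyl acetate, t-BuOMe, rt) would give (R)-3-hydroxy-2-(2,3,4,5-tetramethoxyphenyl)propyl acetate F7. This would be kept under neutral conditions to avoid acyl migration. Appel bromination (CBr4, PPh3, CH2Cl2, 0 °C) would give (S)-3-bromo-2-(2,3,4,5-tetramethoxyphenyl)propyl acetate F8. Acidic methanolysis (AcCl, MeOH, 0 °C to rt) would then give 8.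

Step 2 (nickel coupling). Protodeboronation of the electron-rich, ortho-methoxy boronic acid under the strongly basic alcoholic conditions could outrun transmetalation, and the ortho substituent slows the coupling.

The fallback sets out from 1 and returns at 6, avoiding both the boron reagent and the strong base. Arene 1 would be brominated (N-bromosuccinimide, MeCN, rt) to 1-bromo-2,3,4,5-tetramethoxybenzene F9. Nickel-catalysed reductive cross-electrophile coupling with 3-iodooxetane 5 (NiI2, 4,4′-di-tert-butyl-2,2′-bipyridine, Zn, NaI, DMA, 60 °C) would then give 6.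

**Further compounds**
F1 | step 7 | 1-(benzyloxy)-3-bromo-4-iodo-2-methoxybenzene | COc1c(Br)c(I)ccc1OCc1ccccc1
F2 | step 7 | (S)-[3-bromo-2-(2,3,4,5-tetramethoxyphenyl)propoxy](tert-butyl)dimethylsilane | COc1cc([C@H](CBr)CO[Si](C)(C)C(C)(C)C)c(OC)c(OC)c1OC
F3 | step 7 | (S)-[3-[(tert-butyldimethylsilyl)oxy]-2-(2,3,4,5-tetramethoxyphenyl)propyl]zinc bromide | COc1cc([C@H](C[Zn]Br)CO[Si](C)(C)C(C)(C)C)c(OC)c(OC)c1OC
F4 | step 7 | (S)-[3-[4-(benzyloxy)-2-bromo-3-methoxyphenyl]-2-(2,3,4,5-tetramethoxyphenyl)propoxy](tert-butyl)dimethylsilane | COc1cc([C@H](Cc2ccc(OCc3ccccc3)c(OC)c2Br)CO[Si](C)(C)C(C)(C)C)c(OC)c(OC)c1OC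
F5 | step 7 | (S)-3-[4-(benzyloxy)-2-bromo-3-methoxyphenyl]-2-(2,3,4,5-tetramethoxyphenyl)propan-1-ol | COc1cc([C@H](Cc2ccc(OCc3ccccc3)c(OC)c2Br)CO)c(OC)c(OC)c1OC
F6 | step 3 | 2-(2,3,4,5-tetramethoxyphenyl)propane-1,3-diol | COc1cc(C(CO)CO)c(OC)c(OC)c1OC
F7 | step 3 | (R)-3-hydroxy-2-(2,3,4,5-tetramethoxyphenyl)propyl acetate | COc1cc([C@H](CO)COC(C)=O)c(OC)c(OC)c1OC
F8 | step 3 | (S)-3-bromo-2-(2,3,4,5-tetramethoxyphenyl)propyl acetate | COc1cc([C@H](CBr)COC(C)=O)c(OC)c(OC)c1OC
F9 | step 2 | 1-bromo-2,3,4,5-tetramethoxybenzene | COc1cc(Br)c(OC)c(OC)c1OC
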